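## The problem

Compound 9 is a diaryl ether in which two dibrominated ortho-hydroxyphenyl rings share one oxygen. It has no stereocenter and no ring to close, so the whole difficulty is positional. Ring B (ether carbon C1', hydroxyl on C2', bromine on C3' and C5') carries its bromines ortho and para to the hydroxyl, the pattern that any phenol bromination delivers. Ring A (hydroxyl on C1, ether carbon C2, bromine on C3 and C5) carries both bromines meta to its hydroxyl and ortho/para to the ether oxygen, so this hydroxyl cannot have directed them. The ether bond joins C2, flanked by C1–OH and C3–Br, to C1', flanked by C2'–OH. The coupling is therefore hindered, has to tell the two oxygens of each catechol-type ring apart, and has to decide which ring is the electrophile. Four aryl–bromine bonds must survive, which excludes metal-catalysed C–O coupling at carbon–halogen bonds, organolithium reagents and hydrogenolysis. The acidic, oxidisable bromophenols are best unveiled late. The enabling feature is that a formyl carbon on C1 of ring A, in place of the hydroxyl, is meta to C3 and C5 and ortho to C2. It accounts for the bromine pattern, activates a C2–F bond toward phenoxide attack, and can then be exchanged for oxygen by a peracid-induced aryl shift.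

## Retrosynthesis

**9 ⇒ 8.** The first cut is the O–CH3 bond of a methyl ether on the ring B hydroxyl (C2'–O), which leads from 9 to 8. The two hydroxyls of 9 sit on different rings and are formed at different times. The ring B oxygen must be capped while the other ring B oxygen acts as nucleophile and while peracid is present. A methyl group survives carbonate, heat and mCPBA, and BBr3 removes it without touching the diaryl ether or the bromides. The forward step only has to cleave one O–CH3 bond.

**8 ⇒ 6.** The second cut is the C1–O bond of ring A. It is replaced by a C1–CHO bond, so that 8 descends from aldehyde 6 through the formate 7. This cut is preferred over cutting a C–Br bond or the ether bond at this stage because the formyl group does three jobs that the hydroxyl cannot: it is meta to both bromines, it is ortho to the ether carbon, and it is an acceptor. The forward reaction must add a peracid to the formyl group and move ring A, not hydride, from carbon to oxygen. The C2 aryloxy oxygen ortho to the migrating carbon is the substrate feature that should bias this.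

**6 ⇒ 4 + 5.** The third cut is the C2–O ether bond on the ring A side, giving phenol 4 and fluoroaldehyde 5. Cutting on the ring B side instead (C1'–O) would require an electrophilic ring B, which has no acceptor group. Ring A has the formyl group ortho to C2 and needs no metal catalyst, so the four bromines are never exposed to oxidative addition. The precursors are two monocyclic benzenes. 5 is an article of commerce, and its bromines sit where a meta-directing formyl and an ortho/para-directing fluorine jointly send an electrophile. The forward reaction is a phenoxide displacement of fluoride at a carbon flanked by formyl and bromine.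

**4 ⇒ 2 ⇒ 1.** The last cuts are the C1'–O(H) bond of 4, again traced to a formyl carbon in 2 through formate 3, and the O–CH3 bond of 2, which leads to 1. This is preferred over brominating a ring B phenol because 1 is purchased with both bromines ortho and para to its oxygen and with a carbon substituent at the position that must become the nucleophilic oxygen. Methylation makes the existing oxygen the protected one, and the oxidation creates the free one, so the two ring B oxygens are differentiated without any selective protection. The forward reactions are a Williamson methylation and the same aryl-shift oxidation as in the key step, here on a simpler substrate where it can be tested first.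

## Roads not taken

**Alternative 1:** Ring A is assembled, not bought. The C2–C3 and C1–C6 bonds are cut, leading to 3,5-dibromo-2-pyrone A1 and the aryloxy-substituted alkynyl pinacol boronate A2.
- Forward key step: the two are heated, the [4+2] adduct loses CO2, and arylboronate A3 emerges with both bromines, the ether oxygen and a boron substituent on C1 standing in for the hydroxyl.
- Merits: the bromines arrive meta to the future hydroxyl without any directing group. Oxidation of a C–B bond to C–OH has none of the migratory ambiguity of a formyl oxidation, and in that respect this road is surer than the chosen one.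
- Weak points: A2 is an ynol ether with boron on the same triple bond, a reagent class without a secure preparation and of doubtful stability. The cycloaddition must orient so that the oxygen-bearing alkyne carbon bonds to C3 of A1 and the boron-bearing carbon to C6, which is not assured, and it needs prolonged heating. A3 carries ring B without bromine, so two C–Br bonds must still be introduced ortho and para to a freed ring B hydroxyl while the ring A oxygen stays masked.
- Comparison: the road is longer and its key step rests on an unproven reagent. Against the cleaner final C–O formation, the chosen plan sets purchased bromine patterns on both rings and three well-known reaction types.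

**Alternative 2:** The C3'–Br and C5'–Br bonds and the aromaticity of ring B are removed, and ring B is carried as a cyclohexanone. 4,6-Dibromoguaiacol A4 would be O-alkylated with 2-chlorocyclohexanone A5 to the aryloxy ketone A6.
- Forward key step: A6 is treated with excess Br2 in acetic acid, which should brominate alpha to the carbonyl, eliminate HBr twice and brominate the new phenol to give A7. Demethylation would finish.
- Merits: on paper this is the shortest road, three or four steps from very cheap materials. It uses the fact that the ring A bromines are ortho/para to the oxygen that becomes the ether. In step count and cost it is better than the chosen plan.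
- Weak points: the aromatisation is a cascade of several brominations and eliminations with no handle on their order. Bromination at the carbon that bears the aryloxy group invites loss of the aryloxide. The number and placement of bromines on the new ring are set only by the stoichiometry of Br2. Ring A in A6 and A7 still has free positions ortho and para to its methoxy group that hot Br2 and HBr can attack.
- Comparison: against the brevity, the chosen plan sets positional certainty. Every substituent of 9 is fixed either by a purchased pattern or by attack at one defined carbon, and no step depends on the order of events in a cascade.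

**Alternative 3:** The C3–Br and C5–Br bonds of ring A are cut and replaced by C–N bonds, so both bromines descend from nitro groups. Phenol 4 would displace chloride from 2-chloro-1-methoxy-3,5-dinitrobenzene A8 to give dinitro ether A9, and reduction would give diamine A10.
- Forward key step: A10 is bis-diazotised and both diazonium groups are replaced by bromide (tert-butyl nitrite with CuBr2, or NaNO2/HBr then CuBr) to give the dimethyl ether A11. Both methyl ethers are then cleaved together.
- Merits: the ether-forming displacement is activated by one ortho and one para nitro group and is much easier than step 3 of the chosen route, so on this point the road is clearly better. The bromine positions are unambiguous, and the final deprotection is a single operation.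
- Weak points: the nitro groups must be reduced without touching the ring B bromides. A meta-phenylenediamine on an alkoxy- and aryloxy-substituted ring is prone to azo self-coupling during diazotisation. Two Sandmeyer exchanges on one ring compound the losses from hydrodediazoniation. A8 is not a stock item and needs its own preparation, and the route still requires phenol 4.
- Comparison: the chosen plan converts one substituent of ring A in one oxidation, whereas this road needs a reduction and two nitrogen-to-bromine exchanges. Against the easier displacement, the chosen plan sets a shorter sequence and the absence of polynitro and diazonium intermediates.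

Key step: step 4

Remark on the chemistry: 5 is taken as a purchasable building block, and 9 has no stereocenter, so no configuration has to be set anywhere in the route.

## Route

Step 1
Reactants: 1 3,5-dibromosalicylaldehyde (3,5-dibromo-2-hydroxybenzaldehyde)
Product: 2 3,5-dibromo-2-methoxybenzaldehyde
Conditions: MeI, K2CO3, DMF, rt
Reagents that add atoms: iodomethane, CI
Why: Williamson O-methylation; the acidic, bromine-flanked phenol is fully deprotonated by K2CO3 and the small electrophile reaches the hindered phenoxide, while the formyl group and bromides are inert.

Step 2
Reactants: 2 3,5-dibromo-2-methoxybenzaldehyde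
Product: 4 3,5-dibromo-2-methoxyphenol, via aryl formate 3 (not isolated)
Conditions: mCPBA, CH2Cl2, 40 °C; aq Na2S2O3 wash; then HCl (cat.), MeOH, rt
Reagents that add atoms: mCPBA (3-chloroperbenzoic acid), OOC(=O)c1cccc(Cl)c1
Why: Baeyer–Villiger oxidation of an ortho-alkoxybenzaldehyde (Dakin-type); the Criegee adduct should rearrange by aryl migration, assisted by the ortho methoxy oxygen, and the labile formate 3 is cleaved by acid-catalysed methanolysis. The bromides and the methyl ether do not react with the peracid.

Step 3
Reactants: 4 3,5-dibromo-2-methoxyphenol; 5 3,5-dibromo-2-fluorobenzaldehyde
Product: 6 3,5-dibromo-2-(3,5-dibromo-2-methoxyphenoxy)benzaldehyde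
Conditions: Cs2CO3, DMF, 60 °C
Reagents that add atoms: none
Why: Nucleophilic aromatic substitution (SNAr); the phenoxide of 4 adds at C2 of 5, where the ortho formyl group stabilises the Meisenheimer adduct and fluoride is the best leaving group. The bromines are meta to the formyl group, are not activated and should stay in place.

Step 4
Reactants: 6 3,5-dibromo-2-(3,5-dibromo-2-methoxyphenoxy)benzaldehyde
Product: 8 3,5-dibromo-2-(3,5-dibromo-2-methoxyphenoxy)phenol, via aryl formate 7 (not isolated)
Conditions: mCPBA, CH2Cl2, 40 °C; aq Na2S2O3 wash; then HCl (cat.), MeOH, rt
Reagents that add atoms: mCPBA (3-chloroperbenzoic acid), OOC(=O)c1cccc(Cl)c1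
Why: Baeyer–Villiger oxidation of an aryl aldehyde (Dakin-type): the peracid adds to the C1 formyl group of 6 to give a tetrahedral hydroxy perester (Criegee adduct). Ring A then shifts from carbon to the proximal peroxide oxygen as 3-chlorobenzoate leaves, giving formate 7 with the new C1–O bond, and acid-catalysed methanolysis releases phenol 8. The closest known reaction type is the peracid oxidation of ortho-alkoxy- and ortho-aryloxybenzaldehydes to phenols, which is established on halogenated rings and is rehearsed in step 2 on the simpler aldehyde 2. No ring is closed and no stereocenter is created. The selectivity required is aryl over hydride migration, since a hydride shift would end in the benzoic acid. It should be secured by the C2 aryloxy oxygen ortho to the migrating carbon, whose lone pair stabilises the electron-deficient migrating terminus of a ring otherwise depleted by two meta bromines, and by working in a non-basic medium. The four C–Br bonds, the diaryl ether and the methyl ether are inert to mCPBA. The oxidisable phenol is released only after the excess peracid has been destroyed by the thiosulfate wash.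

Step 5
Reactants: 8 3,5-dibromo-2-(3,5-dibromo-2-methoxyphenoxy)phenol
Product: 9 3,5-dibromo-2-(3,5-dibromo-2-hydroxyphenoxy)phenol
Conditions: BBr3, CH2Cl2, −78 °C to rt; then H2O
Reagents that add atoms: none
Why: BBr3 cleavage of an aryl methyl ether; boron binds the methoxy oxygen and bromide attacks the methyl carbon by SN2. The diaryl ether has no sp3 carbon to attack and the aryl bromides are inert, so only the O–CH3 bond should break, and hydrolysis of the borate gives 9.

## Compound list

1 | 3,5-dibromosalicylaldehyde (3,5-dibromo-2-hydroxybenzaldehyde) | O=Cc1cc(Br)cc(Br)c1O | starting material
2 | 3,5-dibromo-2-methoxybenzaldehyde | COc1c(Br)cc(Br)cc1C=O | intermediate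
3 | 3,5-dibromo-2-methoxyphenyl formate | COc1c(Br)cc(Br)cc1OC=O | intermediate (not isolated)
4 | 3,5-dibromo-2-methoxyphenol | COc1c(Br)cc(Br)cc1O | intermediate
5 | 3,5-dibromo-2-fluorobenzaldehyde | O=Cc1cc(Br)cc(Br)c1F | starting material
6 | 3,5-dibromo-2-(3,5-dibromo-2-methoxyphenoxy)benzaldehyde | COc1c(Br)cc(Br)cc1Oc1c(C=O)cc(Br)cc1Br | intermediate
7 | 3,5-dibromo-2-(3,5-dibromo-2-methoxyphenoxy)phenyl formate | COc1c(Br)cc(Br)cc1Oc1c(OC=O)cc(Br)cc1Br | intermediate (not isolated)
8 | 3,5-dibromo-2-(3,5-dibromo-2-methoxyphenoxy)phenol | COc1c(Br)cc(Br)cc1Oc1c(O)cc(Br)cc1Br | intermediate
9 | 3,5-dibromo-2-(3,5-dibromo-2-hydroxyphenoxy)phenol | Oc1cc(Br)cc(Br)c1Oc1cc(Br)cc(Br)c1O | target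

## Step count and risks

Total step count: 5. Longest linear sequence: 5 steps (1 → 2 → 4 → 6 → 8 → 9), with 5 entering at step 3.

**Step 4 (key step).** The most likely failure is hydride migration competing with aryl migration in the Criegee adduct, which diverts material to the carboxylic acid oxidation level.
- Cause: ring A carries two bromines meta to the migrating carbon, and the C2 oxygen is flanked on both sides and shared with ring B, so its donation into ring A is weakened. Addition of the peracid to the hindered formyl group may also be slow.
- Fallback: it sets out from 6 and returns to the route at 8. It replaces the hydrogen on the carbonyl by a methyl group, so that the competition becomes aryl against methyl, which aryl wins.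
- Course: MeMgBr (THF, −78 °C) adds to the formyl group to give racemic 1-[3,5-dibromo-2-(3,5-dibromo-2-methoxyphenoxy)phenyl]ethan-1-ol F1. Dess–Martin periodinane oxidises it to 1-[3,5-dibromo-2-(3,5-dibromo-2-methoxyphenoxy)phenyl]ethan-1-one F2. Baeyer–Villiger oxidation with CF3CO3H (from (CF3CO)2O and urea·H2O2, Na2HPO4, CH2Cl2) gives 3,5-dibromo-2-(3,5-dibromo-2-methoxyphenoxy)phenyl acetate F3. Methanolysis (K2CO3, MeOH) gives 8.

**Step 2.** The same misdirected migration can occur here.
- Cause: the methoxy group of 2 is wedged between the formyl group and a bromine and is twisted out of conjugation, so the hydride shift may compete and lower the supply of 4.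
- Fallback: it sets out from 5 and returns at 6. It removes the ring B oxidation altogether by introducing the ring B bromines after the ether bond is made.
- Course: purchased guaiacol (2-methoxyphenol) displaces the fluoride of 5 (Cs2CO3, DMF) to give 3,5-dibromo-2-(2-methoxyphenoxy)benzaldehyde F4. BBr3 demethylation gives 3,5-dibromo-2-(2-hydroxyphenoxy)benzaldehyde F5. Br2 (2 equiv, AcOH, NaOAc, rt) brominates ortho and para to the freed hydroxyl, while the formyl group keeps ring A inert, to give 3,5-dibromo-2-(3,5-dibromo-2-hydroxyphenoxy)benzaldehyde F6. Methylation (MeI, K2CO3, DMF) gives 6.

**Step 3.** The most likely failure is incomplete displacement together with erosion of the formyl group.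
- Cause: the fluoride is flanked by formyl and bromine, and the phenoxide of 4 is a weak nucleophile attenuated by two bromines. Prolonged heating with carbonate can lead to base-induced disproportionation of the aldehyde.
- Fallback: it sets out from 5 (and uses 4) and returns at 6. It replaces the formyl group during the coupling by a smaller, base-stable nitrile that tolerates more forcing conditions.
- Course: 5 is condensed with NH2OH·HCl (NaOAc, EtOH) to (E)-3,5-dibromo-2-fluorobenzaldehyde oxime F7, which is dehydrated (Ac2O, reflux) to 3,5-dibromo-2-fluorobenzonitrile F8. Displacement with 4 (Cs2CO3, DMSO, 80–100 °C) gives 3,5-dibromo-2-(3,5-dibromo-2-methoxyphenoxy)benzonitrile F9. Half-reduction with i-Bu2AlH (toluene, −78 °C) and hydrolysis of the aldimine with aqueous HCl gives 6.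

## Further compounds

F1 | step 4 | 1-[3,5-dibromo-2-(3,5-dibromo-2-methoxyphenoxy)phenyl]ethan-1-ol (racemic) | COc1c(Br)cc(Br)cc1Oc1c(C(C)O)cc(Br)cc1Br
F2 | step 4 | 1-[3,5-dibromo-2-(3,5-dibromo-2-methoxyphenoxy)phenyl]ethan-1-one | COc1c(Br)cc(Br)cc1Oc1c(C(C)=O)cc(Br)cc1Br
F3 | step 4 | 3,5-dibromo-2-(3,5-dibromo-2-methoxyphenoxy)phenyl acetate | COc1c(Br)cc(Br)cc1Oc1c(OC(C)=O)cc(Br)cc1Br
F4 | step 2 | 3,5-dibromo-2-(2-methoxyphenoxy)benzaldehyde | COc1ccccc1Oc1c(C=O)cc(Br)cc1Br
F5 | step 2 | 3,5-dibromo-2-(2-hydroxyphenoxy)benzaldehyde | Oc1ccccc1Oc1c(C=O)cc(Br)cc1Br
F6 | step 2 | 3,5-dibromo-2-(3,5-dibromo-2-hydroxyphenoxy)benzaldehyde | Oc1c(Br)cc(Br)cc1Oc1c(C=O)cc(Br)cc1Br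
F7 | step 3 | (E)-3,5-dibromo-2-fluorobenzaldehyde oxime | O/N=C/c1cc(Br)cc(Br)c1F
F8 | step 3 | 3,5-dibromo-2-fluorobenzonitrile | N#Cc1cc(Br)cc(Br)c1F
F9 | step 3 | 3,5-dibromo-2-(3,5-dibromo-2-methoxyphenoxy)benzonitrile | COc1c(Br)cc(Br)cc1Oc1c(C#N)cc(Br)cc1Br
A1 | alternative 1 | 3,5-dibromo-2H-pyran-2-one (3,5-dibromo-2-pyrone) | O=c1occ(Br)cc1Br
A2 | alternative 1 | 2-[(2-methoxyphenoxy)ethynyl]-4,4,5,5-tetramethyl-1,3,2-dioxaborolane | COc1ccccc1OC#CB1OC(C)(C)C(C)(C)O1
A3 | alternative 1 | 2-[3,5-dibromo-2-(2-methoxyphenoxy)phenyl]-4,4,5,5-tetramethyl-1,3,2-dioxaborolane | COc1ccccc1Oc1c(Br)cc(Br)cc1B1OC(C)(C)C(C)(C)O1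
A4 | alternative 2 | 2,4-dibromo-6-methoxyphenol (4,6-dibromoguaiacol) | COc1cc(Br)cc(Br)c1O
A5 | alternative 2 | 2-chlorocyclohexan-1-one (racemic) | O=C1CCCCC1Cl
A6 | alternative 2 | 2-(2,4-dibromo-6-methoxyphenoxy)cyclohexan-1-one (racemic) | COc1cc(Br)cc(Br)c1OC1CCCCC1=O
A7 | alternative 2 | 2,4-dibromo-6-(2,4-dibromo-6-methoxyphenoxy)phenol | COc1cc(Br)cc(Br)c1Oc1cc(Br)cc(Br)c1O
A8 | alternative 3 | 2-chloro-1-methoxy-3,5-dinitrobenzene | COc1cc([N+](=O)[O-])cc([N+](=O)[O-])c1Cl
A9 | alternative 3 | 1,5-dibromo-2-methoxy-3-(2-methoxy-4,6-dinitrophenoxy)benzene | COc1cc([N+](=O)[O-])cc([N+](=O)[O-])c1Oc1cc(Br)cc(Br)c1OC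
A10 | alternative 3 | 4-(3,5-dibromo-2-methoxyphenoxy)-5-methoxybenzene-1,3-diamine | COc1cc(N)cc(N)c1Oc1cc(Br)cc(Br)c1OC
A11 | alternative 3 | 1,5-dibromo-2-(3,5-dibromo-2-methoxyphenoxy)-3-methoxybenzene | COc1cc(Br)cc(Br)c1Oc1cc(Br)cc(Br)c1OC
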